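**Retrosynthetic overview**
1. Target 25 comes from ring-closing metathesis at C4=C5 of seco-diene 24, which closes the ten-membered carbocycle last. The C9 carbinol comes from Felkin-controlled Luche reduction of ketone 23.
2. The cis-2,3-oxirane and the isopropenyl end come from a reagent-controlled (Z)-γ-chloro-methallylboration of aldehyde 19, followed by ring closure.
3. Key step: the C9 ketone, the C1=C10 enoate carrying C14, and the C2 aldehyde of 19 all come from singlet-oxygen dearomatisation of furan 17. The furan carbons are C9, C10, C1 and C2.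
4. Furan 17 comes from Mitsunobu inversion of alcohol 16 with epoxyangelic acid 15. Alcohol 16 comes from a Zn-Barbier union at C7–C8 of bromobutenolide 8 and furaldehyde 11, which is made from methyl furan-3-carboxylate.
5. Ring order: butenolide (step 3), α-methylene-γ-lactone (step 8), furan opened (step 10), oxirane (step 11), carbocycle (step 13).

Assumption and abbreviations: locants C1–C15 follow germacrane numbering (C6–O lactone, C7–C11, C14 = ester carbon, C15 = ring methyl). Lac = (2R,3S)-4-methylidene-5-oxo-2-[(1E)-prop-1-enyl]oxolan-3-yl. EpAng = (2R,3R)-2,3-dimethyloxirane-2-carbonyl.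

Step 1
Reactants: 1 (E)-crotonaldehyde; 2 vinylmagnesium bromide
Product: 4 (3S,4E)-hexa-1,4-dien-3-ol, via divinylzinc 3 (not isolated)
Conditions: 2, ZnCl2, Et2O, then 1,4-dioxane (Mg salts filtered off); 1, (−)-MIB (5 mol %), toluene, −30 to 0 °C; aq NH4Cl
Reagents that add atoms: none
Why: Amino-alcohol-catalysed asymmetric organozinc addition (Noyori-type vinylation), in which the (−)-MIB–zinc chelate attacks the enal face in the same sense as Et2Zn additions that give S allylic alcohols, and this sets the future C6.

Step 2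
Reactants: 4 (3S,4E)-hexa-1,4-dien-3-ol; 5 2-(bromomethyl)prop-2-enoic acid
Product: 7 (3S,4E)-hexa-1,4-dien-3-yl 2-(bromomethyl)prop-2-enoate, via 2-(bromomethyl)acryloyl chloride 6 (not isolated)
Conditions: 5, (COCl)2, DMF (cat.), CH2Cl2, 0 °C; then 4, i-Pr2NEt, CH2Cl2, −78 to 0 °C
Reagents that add atoms: none
Why: O-acylation through the acid chloride, where the non-nucleophilic base avoids SN2′ attack on the allylic bromide (which DMAP or pyridine would cause) and the carbinol centre is untouched.

Step 3
Reactants: 7 (3S,4E)-hexa-1,4-dien-3-yl 2-(bromomethyl)prop-2-enoate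
Product: 8 (5R)-3-(bromomethyl)-5-[(1E)-prop-1-enyl]furan-2(5H)-one
Conditions: Hoveyda–Grubbs II (5 mol %), CH2Cl2 (0.01 M), 40 °C
Reagents that add atoms: none
Why: Ring-closing metathesis to an α-substituted butenolide, in which the catalyst loads on the terminal vinyl group much faster than on the propenyl group, so the propenyl arm stays as the C5 handle and C6 keeps its configuration (now R by CIP).

Step 4
Reactants: 9 methyl furan-3-carboxylate
Product: 11 methyl 2-formylfuran-3-carboxylate, via methyl 2-lithiofuran-3-carboxylate 10 (not isolated)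
Conditions: LDA, THF, −78 °C; DMF, −78 to 0 °C; 1 M HCl
Reagents that add atoms: N,N-dimethylformamide CN(C)C=O
Why: Directed ortho-lithiation and formylation, since the position between the ring oxygen and the ester is the most acidic and the formyl carbon becomes C8.

Step 5
Reactants: 12 angelic acid
Product: 13 (2Z)-2-methylbut-2-en-1-ol
Conditions: LiAlH4, Et2O, 0 °C; Fieser work-up
Reagents that add atoms: none
Why: Hydride reduction of the acid to the allylic alcohol with the Z geometry retained.

Step 6
Reactants: 13 (2Z)-2-methylbut-2-en-1-ol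
Product: 14 [(2S,3R)-2,3-dimethyloxiran-2-yl]methanol
Conditions: Ti(Oi-Pr)4 (10 mol %), L-(+)-DET (12 mol %), t-BuOOH, 4 Å MS, CH2Cl2, −20 °C
Reagents that add atoms: tert-butyl hydroperoxide CC(C)(C)OO
Why: Sharpless asymmetric epoxidation, where L-(+)-tartrate gives the 2S face as it does for other Z-allylic alcohols (nerol type) and the syn-specific oxygen transfer keeps the two methyl groups trans, which sets both side-chain centres.

Step 7
Reactants: 14 [(2S,3R)-2,3-dimethyloxiran-2-yl]methanol
Product: 15 (2R,3R)-2,3-dimethyloxirane-2-carboxylic acid (epoxyangelic acid)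
Conditions: RuCl3·xH2O (2 mol %), NaIO4, MeCN/EtOAc/H2O, 0 °C to rt
Reagents that add atoms: water O
Why: Catalytic RuO4 oxidation of an epoxy alcohol to the epoxy acid via the aldehyde hydrate, with no stereocentre touched (the C2 descriptor changes from S to R only through CIP ranking).

Step 8
Reactants: 8 (5R)-3-(bromomethyl)-5-[(1E)-prop-1-enyl]furan-2(5H)-one; 11 methyl 2-formylfuran-3-carboxylate
Product: 16 methyl 2-{(R)-hydroxy[(2R,3R)-4-methylidene-5-oxo-2-[(1E)-prop-1-enyl]oxolan-3-yl]methyl}furan-3-carboxylate
Conditions: Zn dust, THF/sat. aq NH4Cl, 0 °C to rt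
Reagents that add atoms: none
Why: Barbier-type SE2′ allylation with a 3-(bromomethyl)butenolide (Dreiding–Schmidt type), in which C7 attacks anti to the propenyl group to give the trans 6,7-lactone, and the ring-locked E-type allylzinc reacts through a Zimmerman–Traxler chair to give the anti adduct, i.e. C8 with the configuration opposite to the target.

Step 9
Reactants: 16 Barbier adduct; 15 epoxyangelic acid
Product: 17 methyl 2-{(S)-(EpAng-oxy)(Lac)methyl}furan-3-carboxylate
Conditions: PPh3, DIAD, toluene, 0 °C to rt
Reagents that add atoms: none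
Why: Mitsunobu esterification installs the side chain and inverts C8 to S in one operation, and the electron-poor 3-carbomethoxyfuran disfavours ionisation so the displacement stays SN2.

Step 10
Reactants: 17 furan epoxyangelate
Product: 19 methyl (2E)-2-[(2S)-2-(EpAng-oxy)-2-(Lac)acetyl]-4-oxobut-2-enoate, via furan endoperoxide 18 (not isolated)
Conditions: O2, TPP (1 mol %), visible light, CH2Cl2, −78 °C; then Me2S, −78 to −20 °C
Reagents that add atoms: oxygen O=O
Why: Furan photooxygenation ([4+2] addition of singlet oxygen) with reductive opening of the endoperoxide destroys the aromatic ring and converts its four carbons at once into the C9 ketone, the C1=C10 enoate and the C2 aldehyde; C9 and C2 were held cis in the ring, so the trisubstituted olefin is formed with the 1(10) geometry of the target, and the electron-poor or sparsely substituted olefins are inert to 1O2.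

Step 11
Reactants: 19 keto-enal; 20 3-chloro-2-methylprop-1-ene
Product: 23 methyl (2E)-2-[(2S)-2-(EpAng-oxy)-2-(Lac)acetyl]-3-[(2R,3S)-3-(prop-1-en-2-yl)oxiran-2-yl]prop-2-enoate, via chloromethallylborane 21 (not isolated), via chlorohydrin 22 (not isolated)
Conditions: 20, (−)-Ipc2BOMe, LiN(c-Hex)2, Et2O, −95 °C; BF3·OEt2; 19, −95 °C; ethanolamine; crude 22, DBU, CH2Cl2, 0 °C
Reagents that add atoms: none
Why: Brown-type asymmetric allylboration with a (Z)-γ-chloroallylborane (the 2-methyl homologue of the known reagent) and Williamson-type closure, in which the chair transition state of the Z-borane gives the syn chlorohydrin, the Ipc groups from (+)-α-pinene fix C2 as R, the aldehyde outruns the hindered C9 ketone, and SN2 loss of chloride inverts C3 to give the cis (2R,3S) oxirane.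

Step 12
Reactants: 23 epoxy ketone
Product: 24 methyl (2E)-2-[(1S,2S)-2-(EpAng-oxy)-1-hydroxy-2-(Lac)ethyl]-3-[(2R,3S)-3-(prop-1-en-2-yl)oxiran-2-yl]prop-2-enoate
Conditions: NaBH4, CeCl3·7H2O, MeOH/CH2Cl2, −78 °C; AcOH quench
Reagents that add atoms: none
Why: Luche 1,2-reduction of the cross-conjugated ketone, where polar Felkin–Anh attack anti to the C8 acyloxy group gives the syn (8S,9S) hydroxy ester, and the low temperature spares the α-methylene lactone and prevents acyl migration.

Step 13
Reactants: 24 seco-diene
Product: 25 target CNP0291485.1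
Conditions: Grubbs II (15 mol %), 1,4-benzoquinone (cat.), CH2Cl2 (0.5 mM), 40 °C
Reagents that add atoms: none
Why: Ring-closing metathesis of the propenyl and isopropenyl ends with loss of propene, where the ten-membered ring accepts only the ring-cis (Z) C4=C5 olefin, no stereocentre is touched, and keeping the bath at or below 40 °C avoids Cope rearrangement of the cis-divinyloxirane.

**Compound list**
1 | (E)-crotonaldehyde | C/C=C/C=O | starting material
2 | vinylmagnesium bromide | C=C[Mg]Br | starting material
3 | divinylzinc | C=C[Zn]C=C | intermediate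
4 | (3S,4E)-hexa-1,4-dien-3-ol | C/C=C/[C@@H](O)C=C | intermediate
5 | 2-(bromomethyl)prop-2-enoic acid | C=C(CBr)C(=O)O | starting material
6 | 2-(bromomethyl)acryloyl chloride | C=C(CBr)C(=O)Cl | intermediate
7 | (3S,4E)-hexa-1,4-dien-3-yl 2-(bromomethyl)prop-2-enoate | C/C=C/[C@@H](OC(=O)C(=C)CBr)C=C | intermediate
8 | (5R)-3-(bromomethyl)-5-[(1E)-prop-1-enyl]furan-2(5H)-one | C/C=C/[C@H]1OC(=O)C(CBr)=C1 | intermediate
9 | methyl furan-3-carboxylate | COC(=O)c1ccoc1 | starting material
10 | methyl 2-lithiofuran-3-carboxylate | COC(=O)c1ccoc1[Li] | intermediate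
11 | methyl 2-formylfuran-3-carboxylate | COC(=O)c1ccoc1C=O | intermediate
12 | angelic acid | C/C=C(/C)C(=O)O | starting material
13 | (2Z)-2-methylbut-2-en-1-ol | C/C=C(/C)CO | intermediate
14 | [(2S,3R)-2,3-dimethyloxiran-2-yl]methanol | OC[C@]1(C)O[C@@H]1C | intermediate
15 | (2R,3R)-2,3-dimethyloxirane-2-carboxylic acid | OC(=O)[C@]1(C)O[C@@H]1C | intermediate
16 | Barbier adduct (6R; C7 as in target; 8R, epimeric to target) | C=C1C(=O)O[C@H](/C=C/C)[C@H]1[C@@H](O)c1occc1C(=O)OC | intermediate
17 | furan epoxyangelate (6R,7S,8S) | C=C1C(=O)O[C@H](/C=C/C)[C@H]1[C@H](OC(=O)[C@]1(C)O[C@@H]1C)c1occc1C(=O)OC | intermediate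
18 | furan endoperoxide (2,3,7-trioxabicyclo[2.2.1]hept-5-ene; new bridgeheads unassigned) | C=C1C(=O)O[C@H](/C=C/C)[C@H]1[C@H](OC(=O)[C@]1(C)O[C@@H]1C)C12OOC(O1)C=C2C(=O)OC | intermediate
19 | keto-enal (C9 ketone, C2 aldehyde, C9 and C2 cis on C1=C10) | C=C1C(=O)O[C@H](/C=C/C)[C@H]1[C@H](OC(=O)[C@]1(C)O[C@@H]1C)C(=O)/C(C(=O)OC)=C\C=O | intermediate
20 | 3-chloro-2-methylprop-1-ene | C=C(C)CCl | starting material
21 | (Z)-(3-chloro-2-methylallyl)diisopinocampheylborane (Ipc from (+)-α-pinene) | Cl/C=C(/C)CB([C@@H]1C[C@@H]2C[C@H]([C@H]1C)C2(C)C)[C@@H]1C[C@@H]2C[C@H]([C@H]1C)C2(C)C | intermediate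
22 | syn chlorohydrin (2R,3R) | C=C1C(=O)O[C@H](/C=C/C)[C@H]1[C@H](OC(=O)[C@]1(C)O[C@@H]1C)C(=O)/C(C(=O)OC)=C\[C@@H](O)[C@H](Cl)C(C)=C | intermediate
23 | cis-epoxy ketone (2R,3S,6R,7S,8S) | C=C1C(=O)O[C@H](/C=C/C)[C@H]1[C@H](OC(=O)[C@]1(C)O[C@@H]1C)C(=O)/C(C(=O)OC)=C\[C@H]1O[C@H]1C(C)=C | intermediate
24 | seco-diene alcohol (2R,3S,6R,7S,8S,9S) | C=C1C(=O)O[C@H](/C=C/C)[C@H]1[C@H](OC(=O)[C@]1(C)O[C@@H]1C)[C@@H](O)/C(C(=O)OC)=C\[C@H]1O[C@H]1C(C)=C | intermediate
25 | CNP0291485.1 | C=C1C(=O)O[C@@H]2/C=C(/C)[C@@H]3O[C@@H]3/C=C(/C(=O)OC)[C@H](O)[C@@H](OC(=O)[C@]3(C)O[C@@H]3C)[C@@H]12 | target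

Total step count: 13. Longest linear sequence: 9 (steps 1–3 and 8–13).

**Steps most likely to fail**

Step 13 forms a ten-membered ring and a trisubstituted olefin next to an oxirane. The fallback sets out from 23 and comes back at 25. The ring is closed one stage earlier, on the ketone. There C9 is sp2 and no OH···ester hydrogen bond folds the chain, and metathesis gives the macrocyclic 9-oxo germacranolide F3. The C9 carbinol is then made by Luche reduction of the ring ketone, so its configuration rests on peripheral attack on the macrocycle instead of on acyclic Felkin control.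

Step 11 uses a new homologue of the chloroallylborane. The free (Z)-γ-hydroxy-enone 22 can also fall back to a furan by cyclodehydration. The fallback sets out from 19 and 20 and comes back at 23. The oxirane is made in a single sulfur-ylide epoxidation, so no free C2 hydroxyl ever sits cis to the C9 ketone. Compound 20 is quaternised with tetrahydrothiophene to 1-(2-methylprop-2-enyl)thiolan-1-ium chloride F4. Its ylide (phosphazene base, −78 °C) adds to the aldehyde of 19, and the cis isomer 23 is separated from the trans epoxide.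

Step 9 is an SN2 displacement at a hindered carbinol, with elimination towards C7 as a competing path. The fallback sets out from 8 and 11 and comes back at 17. The C7–C8 bond is formed through an open instead of a closed transition state. Compound 8 is converted with hexabutylditin and Pd(0) into (5R)-5-[(1E)-prop-1-enyl]-3-[(tributylstannyl)methyl]furan-2(5H)-one F1. Its BF3·OEt2-promoted addition to 11 (antiperiplanar, syn-selective) gives the 8S alcohol methyl 2-{(S)-hydroxy[(2R,3R)-4-methylidene-5-oxo-2-[(1E)-prop-1-enyl]oxolan-3-yl]methyl}furan-3-carboxylate F2. F2 is acylated with 15 with retention (Yamaguchi mixed anhydride) to give 17.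

**Further compounds**
F1 | step 9 | (5R)-5-[(1E)-prop-1-enyl]-3-[(tributylstannyl)methyl]furan-2(5H)-one | C/C=C/[C@H]1OC(=O)C(C[Sn](CCCC)(CCCC)CCCC)=C1
F2 | step 9 | methyl 2-{(S)-hydroxy[(2R,3R)-4-methylidene-5-oxo-2-[(1E)-prop-1-enyl]oxolan-3-yl]methyl}furan-3-carboxylate | C=C1C(=O)O[C@H](/C=C/C)[C@H]1[C@H](O)c1occc1C(=O)OC
F3 | step 13 | macrocyclic 9-oxo germacranolide (9-dehydro-25) | C=C1C(=O)O[C@@H]2/C=C(/C)[C@@H]3O[C@@H]3/C=C(/C(=O)OC)C(=O)[C@@H](OC(=O)[C@]3(C)O[C@@H]3C)[C@@H]12
F4 | step 11 | 1-(2-methylprop-2-enyl)thiolan-1-ium chloride | C=C(C)C[S+]1CCCC1.[Cl-]
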